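**Strategy.** The dihydrochalcone is cut at the Cα–Cβ bond into a ring A methyl ketone and a ring B aldehyde. The chromane of ring A comes from a 2H-chromene made by gold-catalysed 6-endo-dig hydroarylation of an aryl 1,1-dimethylpropargyl ether, which forms C4–C4a and closes the pyran ring in one operation. The step exploits the position of the acyl carbon C6 para to O1: the precursor, 2,6-bis(methoxymethoxy)-4-[(2-methylbut-3-yn-2-yl)oxy]benzaldehyde, has a mirror plane through C6 and O1, so the two carbons ortho to the ether oxygen are identical and only one chromene can form.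

Key step: step 3

Remark on ring B: the target has the free hydroxyl at C3′ and the methoxy group at C4′, next to the prenyl group at C5′. In 5-bromovanillin (9) the two oxygen functions are the other way round, so the methyl group is moved from O3 to O4 (steps 7 and 8) before the prenyl group is attached.

Remark on stereochemistry: the target is achiral; the carbinol centres of 7 and 14 form as racemates and are removed again in the following operation.

**Route**

Step 1
Reactants: 1 2,4,6-trihydroxybenzaldehyde; 2 3-chloro-3-methylbut-1-yne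
Product: 3 2,6-dihydroxy-4-[(2-methylbut-3-yn-2-yl)oxy]benzaldehyde
Conditions: 2 (1.1 equiv), CuCl2·2H2O (1 mol%), DBU (1.1 equiv), MeCN, 0 °C
Reagents that add atoms: none
Why: Copper-catalysed propargylic etherification of a phenol; one equivalent of DBU deprotonates the 4-OH, which is the most acidic (para to CHO) and the only hydroxyl not hydrogen-bonded to the formyl oxygen, so this phenoxide alone should capture the copper-bound propargyl electrophile.

Step 2
Reactants: 3 2,6-dihydroxy-4-[(2-methylbut-3-yn-2-yl)oxy]benzaldehyde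
Product: 4 2,6-bis(methoxymethoxy)-4-[(2-methylbut-3-yn-2-yl)oxy]benzaldehyde
Conditions: NaH (2.5 equiv), MOMCl (2.5 equiv), DMF, 0 °C to rt
Reagents that add atoms: chloromethyl methyl ether (MOMCl), COCCl
Why: Williamson-type O-alkylation of both sodium phenoxides; full deprotonation breaks the chelate to the aldehyde so that both ortho hydroxyls react, while the non-enolisable aldehyde and the terminal alkyne are untouched at this temperature.

Step 3
Reactants: 4 2,6-bis(methoxymethoxy)-4-[(2-methylbut-3-yn-2-yl)oxy]benzaldehyde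
Product: 5 5,7-bis(methoxymethoxy)-2,2-dimethyl-2H-chromene-6-carbaldehyde
Conditions: Ph3PAuNTf2 (2–5 mol%), CH2Cl2 (dry), rt
Reagents that add atoms: none
Why: Cationic monovalent gold from Ph3PAuNTf2 binds the terminal alkyne as a π-acid, the arene carbon ortho to the ether oxygen attacks the terminal alkyne carbon in a Friedel–Crafts manner, and rearomatisation followed by protodeauration of the vinyl-gold species releases the 2H-chromene and the catalyst. The closest known reaction type is the gold- or platinum-catalysed cycloisomerisation (intramolecular hydroarylation) of aryl propargyl ethers to 2H-chromenes. The pyran ring closes in the 6-endo-dig mode with C4–C4a as the only new skeletal bond, and no stereocentre is created. The step needs 6-endo over 5-exo closure, which the unsubstituted alkyne terminus and the gem-dimethyl group at the propargylic carbon secure. Site selectivity on the arene is not an issue, because the mirror plane through C6 and O1 makes the two ortho carbons identical; each is activated by the ether oxygen, one ortho OMOM and one para OMOM group and is only meta to the formyl group. The MOM acetals and the aldehyde should be inert to this non-protic, weakly Lewis acidic catalyst in dry CH2Cl2.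

Step 4
Reactants: 5 5,7-bis(methoxymethoxy)-2,2-dimethyl-2H-chromene-6-carbaldehyde
Product: 6 5,7-bis(methoxymethoxy)-2,2-dimethyl-3,4-dihydro-2H-chromene-6-carbaldehyde
Conditions: H2 (1 atm), 10% Pd/C, Ph2S (1 mol%), EtOAc, rt
Reagents that add atoms: none
Why: Heterogeneous catalytic hydrogenation of the cis-disubstituted styrenic C3=C4 bond; the sulfide-moderated palladium surface and the neutral aprotic solvent should spare the hindered, electron-rich aryl aldehyde and the MOM acetals.

Step 5
Reactants: 6 5,7-bis(methoxymethoxy)-2,2-dimethyl-3,4-dihydro-2H-chromene-6-carbaldehyde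
Product: 7 racemic 1-[5,7-bis(methoxymethoxy)-2,2-dimethyl-3,4-dihydro-2H-chromen-6-yl]ethan-1-ol
Conditions: MeMgBr (1.3 equiv), THF, 0 °C; then aq. NH4Cl
Reagents that add atoms: methylmagnesium bromide, C[Mg]Br
Why: Grignard 1,2-addition to an aldehyde, assisted by chelation of magnesium between the carbonyl and an ortho MOM oxygen; the carbinol centre forms as a racemate and is oxidised away in step 6.

Step 6
Reactants: 7 racemic 1-[5,7-bis(methoxymethoxy)-2,2-dimethyl-3,4-dihydro-2H-chromen-6-yl]ethan-1-ol
Product: 8 1-[5,7-bis(methoxymethoxy)-2,2-dimethyl-3,4-dihydro-2H-chromen-6-yl]ethan-1-one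
Conditions: Dess–Martin periodinane (1.3 equiv), pyridine (3 equiv), CH2Cl2, 0 °C to rt
Reagents that add atoms: none
Why: Dess–Martin oxidation of a secondary benzylic alcohol to the aryl methyl ketone; the pyridine buffer keeps the acetic acid formed from cleaving the MOM acetals.

Step 7
Reactants: 9 5-bromovanillin (3-bromo-4-hydroxy-5-methoxybenzaldehyde)
Product: 10 3-bromo-4,5-dihydroxybenzaldehyde
Conditions: AlCl3 (1.2 equiv), pyridine (4.4 equiv), CH2Cl2, reflux; then 2 M HCl
Reagents that add atoms: none
Why: Lewis acid-assisted O-demethylation of an ortho-hydroxyanisole; aluminium chelated between the phenoxide and the neighbouring methoxy oxygen activates the methyl group for SN2 removal by pyridine, and aldehyde and aryl bromide are inert.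

Step 8
Reactants: 10 3-bromo-4,5-dihydroxybenzaldehyde
Product: 11 3-bromo-5-hydroxy-4-methoxybenzaldehyde
Conditions: MeI (1.05 equiv), Li2CO3 (1.2 equiv), DMF, 40 °C
Reagents that add atoms: iodomethane, CI
Why: Regioselective Williamson methylation of a catechol aldehyde; the weak base forms only the phenoxide of the 4-OH, which is the more acidic (para to CHO, ortho to Br), and this oxygen is methylated.

Step 9
Reactants: 11 3-bromo-5-hydroxy-4-methoxybenzaldehyde
Product: 12 3-bromo-4-methoxy-5-(methoxymethoxy)benzaldehyde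
Conditions: MOMCl (1.5 equiv), i-Pr2NEt (2 equiv), CH2Cl2, 0 °C to rt
Reagents that add atoms: chloromethyl methyl ether (MOMCl), COCCl
Why: Standard MOM protection of an unhindered, non-chelated phenol, chosen so that all three phenols of the final intermediate are released together in step 13.

Step 10
Reactants: 12 3-bromo-4-methoxy-5-(methoxymethoxy)benzaldehyde
Product: 13 4-methoxy-3-(methoxymethoxy)-5-(3-methylbut-2-en-1-yl)benzaldehyde
Conditions: tributyl(3-methylbut-2-en-1-yl)stannane (1.3 equiv), Pd(PPh3)4 (5 mol%), DMF, 100 °C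
Reagents that add atoms: tributyl(3-methylbut-2-en-1-yl)stannane, CCCC[Sn](CCCC)(CCCC)CC=C(C)C
Why: Stille coupling; zerovalent palladium inserts into the C–Br bond, the prenyl group is transferred from tin and reductive elimination at the less hindered CH2 terminus should give the linear prenyl arene, with aldehyde and MOM ether tolerated.

Step 11
Reactants: 8 1-[5,7-bis(methoxymethoxy)-2,2-dimethyl-3,4-dihydro-2H-chromen-6-yl]ethan-1-one; 13 4-methoxy-3-(methoxymethoxy)-5-(3-methylbut-2-en-1-yl)benzaldehyde
Product: 15 (E)-1-[5,7-bis(methoxymethoxy)-2,2-dimethyl-3,4-dihydro-2H-chromen-6-yl]-3-[4-methoxy-3-(methoxymethoxy)-5-(3-methylbut-2-en-1-yl)phenyl]prop-2-en-1-one, via β-hydroxy ketone 14 (not isolated)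
Conditions: KOH (5 equiv), EtOH, rt to 50 °C
Reagents that add atoms: none
Why: Claisen–Schmidt condensation of a methyl ketone with a non-enolisable aldehyde; the racemic aldol adduct 14 loses water by E1cB elimination to the thermodynamically preferred (E)-enone, and MOM ethers and the prenyl group are stable to base.

Step 12
Reactants: 15 (E)-1-[5,7-bis(methoxymethoxy)-2,2-dimethyl-3,4-dihydro-2H-chromen-6-yl]-3-[4-methoxy-3-(methoxymethoxy)-5-(3-methylbut-2-en-1-yl)phenyl]prop-2-en-1-one
Product: 16 1-[5,7-bis(methoxymethoxy)-2,2-dimethyl-3,4-dihydro-2H-chromen-6-yl]-3-[4-methoxy-3-(methoxymethoxy)-5-(3-methylbut-2-en-1-yl)phenyl]propan-1-one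
Conditions: [(Ph3P)CuH]6 (0.4 equiv), degassed H2O (5 equiv), toluene, rt
Reagents that add atoms: none
Why: Copper hydride conjugate reduction of an enone; the soft hydride adds only at Cβ of the polarised C=C, water protonates the copper enolate, and the isolated trisubstituted prenyl alkene, the ketone and the acetals should not react.

Step 13
Reactants: 16 1-[5,7-bis(methoxymethoxy)-2,2-dimethyl-3,4-dihydro-2H-chromen-6-yl]-3-[4-methoxy-3-(methoxymethoxy)-5-(3-methylbut-2-en-1-yl)phenyl]propan-1-one
Product: 17 1-(5,7-dihydroxy-2,2-dimethyl-3,4-dihydro-2H-chromen-6-yl)-3-[3-hydroxy-4-methoxy-5-(3-methylbut-2-en-1-yl)phenyl]propan-1-one (CNP0408176.0)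
Conditions: 3 M aq. HCl, MeOH, rt to 40 °C
Reagents that add atoms: none
Why: Acid-catalysed acetal exchange with methanol removes all three MOM groups; the prenyl group has only a methoxy neighbour, so it cannot close to a chromane, and it should survive the mild acid.

**Compound list**

1 | 2,4,6-trihydroxybenzaldehyde | O=Cc1c(O)cc(O)cc1O | starting material
2 | 3-chloro-3-methylbut-1-yne | C#CC(C)(C)Cl | starting material
3 | 2,6-dihydroxy-4-[(2-methylbut-3-yn-2-yl)oxy]benzaldehyde | C#CC(C)(C)Oc1cc(O)c(C=O)c(O)c1 | intermediate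
4 | 2,6-bis(methoxymethoxy)-4-[(2-methylbut-3-yn-2-yl)oxy]benzaldehyde | C#CC(C)(C)Oc1cc(OCOC)c(C=O)c(OCOC)c1 | intermediate
5 | 5,7-bis(methoxymethoxy)-2,2-dimethyl-2H-chromene-6-carbaldehyde | O=Cc1c(OCOC)cc2c(c1OCOC)C=CC(C)(C)O2 | intermediate
6 | 5,7-bis(methoxymethoxy)-2,2-dimethyl-3,4-dihydro-2H-chromene-6-carbaldehyde | O=Cc1c(OCOC)cc2c(c1OCOC)CCC(C)(C)O2 | intermediate
7 | racemic 1-[5,7-bis(methoxymethoxy)-2,2-dimethyl-3,4-dihydro-2H-chromen-6-yl]ethan-1-ol | CC(O)c1c(OCOC)cc2c(c1OCOC)CCC(C)(C)O2 | intermediate
8 | 1-[5,7-bis(methoxymethoxy)-2,2-dimethyl-3,4-dihydro-2H-chromen-6-yl]ethan-1-one | CC(=O)c1c(OCOC)cc2c(c1OCOC)CCC(C)(C)O2 | intermediate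
9 | 5-bromovanillin (3-bromo-4-hydroxy-5-methoxybenzaldehyde) | COc1cc(C=O)cc(Br)c1O | starting material
10 | 3-bromo-4,5-dihydroxybenzaldehyde | O=Cc1cc(O)c(O)c(Br)c1 | intermediate
11 | 3-bromo-5-hydroxy-4-methoxybenzaldehyde | COc1c(O)cc(C=O)cc1Br | intermediate
12 | 3-bromo-4-methoxy-5-(methoxymethoxy)benzaldehyde | COCOc1cc(C=O)cc(Br)c1OC | intermediate
13 | 4-methoxy-3-(methoxymethoxy)-5-(3-methylbut-2-en-1-yl)benzaldehyde | COCOc1cc(C=O)cc(CC=C(C)C)c1OC | intermediate
14 | racemic 1-[5,7-bis(methoxymethoxy)-2,2-dimethyl-3,4-dihydro-2H-chromen-6-yl]-3-hydroxy-3-[4-methoxy-3-(methoxymethoxy)-5-(3-methylbut-2-en-1-yl)phenyl]propan-1-one (β-hydroxy ketone, not isolated) | COCOc1cc(C(O)CC(=O)c2c(OCOC)cc3c(c2OCOC)CCC(C)(C)O3)cc(CC=C(C)C)c1OC | intermediate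
15 | (E)-1-[5,7-bis(methoxymethoxy)-2,2-dimethyl-3,4-dihydro-2H-chromen-6-yl]-3-[4-methoxy-3-(methoxymethoxy)-5-(3-methylbut-2-en-1-yl)phenyl]prop-2-en-1-one | COCOc1cc(/C=C/C(=O)c2c(OCOC)cc3c(c2OCOC)CCC(C)(C)O3)cc(CC=C(C)C)c1OC | intermediate
16 | 1-[5,7-bis(methoxymethoxy)-2,2-dimethyl-3,4-dihydro-2H-chromen-6-yl]-3-[4-methoxy-3-(methoxymethoxy)-5-(3-methylbut-2-en-1-yl)phenyl]propan-1-one | COCOc1cc(CCC(=O)c2c(OCOC)cc3c(c2OCOC)CCC(C)(C)O3)cc(CC=C(C)C)c1OC | intermediate
17 | 1-(5,7-dihydroxy-2,2-dimethyl-3,4-dihydro-2H-chromen-6-yl)-3-[3-hydroxy-4-methoxy-5-(3-methylbut-2-en-1-yl)phenyl]propan-1-one | COc1c(O)cc(CCC(=O)c2c(O)cc3c(c2O)CCC(C)(C)O3)cc1CC=C(C)C | target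

**Count**

Total: 13 steps. Longest linear sequence: 9 steps (steps 1–6, then 11–13); the ring B branch (steps 7–10) joins at step 11.

**Steps most likely to fail**

Step 3. The cationic gold catalyst may ionise the tertiary propargylic C–O bond, which is weakened because the aryl oxygen is para to the formyl group, so that the alkynyl unit is lost before ring closure. Adventitious acid may also strip a MOM group. Fallback: from 4, the ring is closed thermally without metal (N,N-diethylaniline, 180 °C). An aromatic propargyl Claisen rearrangement to either equivalent ortho carbon and tautomerisation should give 4-hydroxy-2,6-bis(methoxymethoxy)-3-(3-methylbuta-1,2-dien-1-yl)benzaldehyde F1 (not isolated). A 1,5-hydrogen shift then leads to (3Z)-2,6-bis(methoxymethoxy)-3-(3-methylbut-2-en-1-ylidene)-4-oxocyclohexa-1,5-diene-1-carbaldehyde F2 (not isolated), whose oxa-6π electrocyclisation gives 5, where the route is rejoined.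

Step 1. Site control may be incomplete: a second hydroxyl or a ring carbon of the phloroglucinol nucleus may be alkylated alongside the para oxygen. Fallback: from 1, the C–O bond is made on a monophenol instead.
- Silylation (TBSCl 1.05 equiv, imidazole, DMF, 0 °C) should take the unchelated para hydroxyl and give 4-[(tert-butyldimethylsilyl)oxy]-2,6-dihydroxybenzaldehyde F3.
- MOMCl and i-Pr2NEt in CH2Cl2 (0 °C to reflux) then give 4-[(tert-butyldimethylsilyl)oxy]-2,6-bis(methoxymethoxy)benzaldehyde F4.
- TBAF buffered with AcOH in THF at 0 °C releases 4-hydroxy-2,6-bis(methoxymethoxy)benzaldehyde F5.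
- The single free phenol of F5 is etherified with 2 (CuCl2·2H2O, DBU, MeCN, 0 °C) to give 4, where the route is rejoined.

Step 10. Allyl transposition during transfer from tin to palladium or at reductive elimination may deliver the branched 1,1-dimethylallyl isomer, and oxidative addition into the electron-rich bromide may be slow. Fallback: from 12, Stille coupling with allyltributylstannane (Pd(PPh3)4, DMF, 90 °C), where transposition is without consequence, gives 4-methoxy-3-(methoxymethoxy)-5-(prop-2-en-1-yl)benzaldehyde F6. Olefin cross-metathesis of F6 with excess 2-methylbut-2-ene (second-generation Grubbs catalyst, (H2IMes)(PCy3)Cl2Ru=CHPh, CH2Cl2, 40 °C) then installs the trisubstituted alkene and gives 13, where the route is rejoined.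

**Further compounds**

F1 | step 3 | 4-hydroxy-2,6-bis(methoxymethoxy)-3-(3-methylbuta-1,2-dien-1-yl)benzaldehyde | CC(C)=C=Cc1c(O)cc(OCOC)c(C=O)c1OCOC
F2 | step 3 | (3Z)-2,6-bis(methoxymethoxy)-3-(3-methylbut-2-en-1-ylidene)-4-oxocyclohexa-1,5-diene-1-carbaldehyde | CC(C)=C/C=C1\C(=O)C=C(OCOC)C(C=O)=C1OCOC
F3 | step 1 | 4-[(tert-butyldimethylsilyl)oxy]-2,6-dihydroxybenzaldehyde | CC(C)(C)[Si](C)(C)Oc1cc(O)c(C=O)c(O)c1
F4 | step 1 | 4-[(tert-butyldimethylsilyl)oxy]-2,6-bis(methoxymethoxy)benzaldehyde | CC(C)(C)[Si](C)(C)Oc1cc(OCOC)c(C=O)c(OCOC)c1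
F5 | step 1 | 4-hydroxy-2,6-bis(methoxymethoxy)benzaldehyde | O=Cc1c(OCOC)cc(O)cc1OCOC
F6 | step 10 | 4-methoxy-3-(methoxymethoxy)-5-(prop-2-en-1-yl)benzaldehyde | COCOc1cc(C=O)cc(CC=C)c1OC
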